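# Proposed total synthesis of CNP0192813.1, (4R,5S,7R,9R,10R,11R)-7,9-bis(3-methylbutanoyloxy)longipin-2-en-1-one (25)

## Analysis of the target

- **Numbering.** Target 25 is the 7,9-bis(3-methylbutanoate) of a longipin-2-en-1-one. The skeleton is numbered C1 (ketone), C2=C3 (C3 bears CH3), C4, C5, C6 (CMe2), C7 (O-acyl), C8 (CH2), C9 (O-acyl), C10 (quaternary, CH3) and C11. These labels are kept for the same atoms in every intermediate.
- **Ring system.** The core is the cyclobutane C4-C5-C11-C10, and both of its diagonals are bridged.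
  - C4 and C11 are joined by the enone bridge C3=C2-C1(=O) on one face. This is ring A, a verbenone-type bicyclo[3.1.1]heptenone.
  - C5 and C10 are joined by C6-C7-C8-C9 on the other face. This is ring C, seven-membered, a bicyclo[4.1.1]octane.
- **Stereocentres.** Four of the six (4R,5S,10R,11R) are the cyclobutane carbons, which the two bridges lock to each other. The other two (7R,9R) form an anti-1,3-diol diester. Each is neopentylic, next to the quaternary carbons C6 and C10.
- **Sensitive groups.**
  - The two secondary esters rule out strong base or hydride late in the route.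
  - The strained cyclobutane opens through cations or radicals at C3.
  - The verbenone-type enone is photolabile.
- **Difficulty.** A cyclobutane must be bridged 1,3 twice, a mode that ordinary fused [2+2] closures do not give. The C5-C6 bond joins a cyclobutane CH to a quaternary carbon. The remote anti-diol must be related to the core in an absolute sense.
- **Feature exploited.**
  - Cutting C4-C10, C5-C11 and C5-C6 unravels all fifteen skeletal carbons into one unbranched head-to-tail farnesane chain, C5-C4-C3-C2-C1-C11-C10-C9-C8-C7-C6, with C5 at its end.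
  - C5 is the only cyclobutane carbon that carries H and a single exocyclic carbon, so it alone can be a ketene carbonyl carbon.
  - C10=C11 then becomes an E-trisubstituted alkene whose polarisation demands exactly the crossed closure.

## Retrosynthetic reasoning

**C2=C3 and the C1 ketone (25 to 24, 23, 22).** The enone is removed first. C1 is carried as a silyl-protected (S)-carbinol and C2-C3 as a saturated bond.
- This keeps ring A free of any alkene or enolisable 1,3-dicarbonyl relation to C5 while the other rings are made.
- It also gives C1 a second role as a temporary stereocentre.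
- The forward reaction is desilylation followed by one-flask oxidation and dehydrogenation. The regiochemistry is unambiguous because the other alpha-carbon, C11, is a bridgehead.

**C5-C6 (22 to 21, 20, 19).** Ring C is cut at its most hindered bond. This cut turns C5 into a carbonyl carbon and C6 into an isopropenyl carbon.
- Forward, a tertiary C6 radical made by hydrogen atom transfer to the alkene of sulfonylhydrazone 20 adds to the C5=N carbon. Loss of sulfinate and N2 then leaves C5-H.
- One operation should give ring C, the C5 stereocentre and the gem-dimethyl group.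
- The chain on C10 can reach only one face of C5.

**C4-C10 and C5-C11 (19 to 18, 17, 16): the key disconnection.** Both bonds are cut at once, so bicyclic cyclobutanone 19 becomes acyclic ketene 18, made from acid 16.
- No other pair of cyclobutane bonds leaves a linear chain.
- No other cyclobutane atom can be the ketene carbon.
- The forward [2+2] must be crossed, must keep the alkene geometry, and must choose one alkene face.

**C1-C2 and the C3 centre (16 to 14, 13, 8 + 11; 11 to 9).**
- The C1 carbinol is delta to the ester carbonyl. The C1-C2 bond is therefore a vinylogous aldol bond between enal 8 and silyl dienolate 11 of the C5 ester 9.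
- The resulting enoate 13 is reduced to 14 before the key step. A conjugated acid would give a vinylketene and leave an exocyclic methylene next to the cyclobutane. That methylene would take up a hydrogen atom as readily as the isopropenyl group, and the four-membered ring would open.

**C8-C9 and the C7 centre (8 to 7, 6, 5, 1 + 2).**
- The anti-1,3-diol is an aldol retron. C8-C9 is made from methyl ketone 1 and enal 2.
- C7 is set by an Evans-Tishchenko reduction. It uses the aldehyde of the ester side chain as both hydride source and acyl source, so the first ester of the target arrives in the stereodefining step.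
- Compounds 1, 2 and 9 are the three isoprene units of the skeleton.

## Alternatives that were turned down

**Alternative 1:** the textbook route. Only C5-C11 is cut, and the forward step is intramolecular alkylation of the cross-conjugated enolate of the fused bicyclo[5.4.0]undecenone mesylate A1.
- The key step makes one bond only.
- A1 already holds five stereocentres and both quaternary carbons in a six-seven ring system. That system has to be reached by annulation and ring expansion.
- The leaving group sits on a secondary carbon next to CMe2, so substitution is slow and elimination or fragmentation competes.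
- The strong base needed does not tolerate the two esters, which adds protecting-group steps.

**Alternative 2:** C4-C10 and C5-C11 are cut with C5-C6 kept. This gives the eleven-membered humulane trienone A2, which would be closed by a transannular [2+2] photocycloaddition. The skeleton and the C9 oxygen could come from zerumbone A3.
- C4 and C11 are three atoms apart, so the rule of five favours first bonding C4 to C11. That leads to a fused five-four-six closure, not the crossed one.
- Irradiation scrambles the dienone geometry.
- The verbenone-type product itself rearranges under the same light.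
- A3 is achiral. It would need C1 oxidation, dehydrogenation to the C2-C5 diene, oxygenation at C7 and a resolution, which costs more than the key step wins.

**Alternative 3:** skeleton first, oxygen last. The bare enone A4 would be made and then hydroxylated at C7-H and C9-H.
- Both sites are neopentylic methylenes shielded by C6 and C10, whereas C8 is the exposed methylene.
- No group is placed to direct an oxidant.
- Two separate oxidations would have to give the anti relation and the right absolute sense.
- The hard tricycle would still have to be built first.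

Key step: step 9

Assumption: aldehyde 2 (an industrial C5 carotenoid building block) and ester 9 are taken as purchasable.

## Route

Step 1
Reactants: 1 3-methylbut-3-en-2-one; 2 (E)-4,4-dimethoxy-2-methylbut-2-enal
Product: 5 (5R,6E)-5-hydroxy-8,8-dimethoxy-2,6-dimethylocta-1,6-dien-3-one, via enol borinate 3 (not isolated), via boron aldolate 4 (not isolated)
Conditions: (-)-Ipc2BCl, Et3N, Et2O, 0 °C; 2, -78 to -20 °C; H2O2, MeOH, pH 7 buffer, 0 °C
Reagents that add atoms: none
Why: Boron-mediated asymmetric aldol reaction of a methyl ketone that can enolise on one side only; the isopinocampheyl ligands should direct the enolate to the Re face of 2 and set 9R, and the neutral conditions spare the acetal. Any minor enantiomer becomes a separable diastereomer after the second asymmetric step (step 6).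

Step 2
Reactants: 5 (5R,6E)-5-hydroxy-8,8-dimethoxy-2,6-dimethylocta-1,6-dien-3-one
Product: 6 (3R,5R,6E)-3-hydroxy-8,8-dimethoxy-2,6-dimethylocta-1,6-dien-5-yl 3-methylbutanoate
Conditions: SmI2 (0.3 equiv), 3-methylbutanal (5 equiv), THF, -10 °C
Reagents that add atoms: 3-methylbutanal, CC(C)CC=O
Why: Evans-Tishchenko reduction: the samarium-bound hemiacetal of the C9 hydroxyl delivers hydride to the C7 ketone through a chair-like bicyclic transition state. This should give the anti (7R,9R) relation and leave the C9 oxygen already acylated with the side chain of the target.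

Step 3
Reactants: 6 (3R,5R,6E)-3-hydroxy-8,8-dimethoxy-2,6-dimethylocta-1,6-dien-5-yl 3-methylbutanoate
Product: 7 (3R,5R,6E)-8,8-dimethoxy-2,6-dimethylocta-1,6-diene-3,5-diyl bis(3-methylbutanoate)
Conditions: 3-methylbutanoyl chloride, pyridine, DMAP (cat.), CH2Cl2, 0 °C to rt
Reagents that add atoms: 3-methylbutanoyl chloride, CC(C)CC(=O)Cl
Why: Standard DMAP-catalysed acylation of an unhindered secondary allylic alcohol; both esters of the target are now in place and also serve as the protecting groups.

Step 4
Reactants: 7 (3R,5R,6E)-8,8-dimethoxy-2,6-dimethylocta-1,6-diene-3,5-diyl bis(3-methylbutanoate)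
Product: 8 (2E,4R,6R)-3,7-dimethyl-1-oxoocta-2,7-diene-4,6-diyl bis(3-methylbutanoate)
Conditions: PPTS (cat.), acetone/H2O, rt
Reagents that add atoms: water, O
Why: Mild acid hydrolysis of an allylic dimethyl acetal unmasks the C1 aldehyde without an oxidation step; the esters and the E-alkene should be stable under these conditions.

Step 5
Reactants: 9 tert-butyl 3-methylbut-2-enoate
Product: 11 tert-butyl[(1-tert-butoxy-3-methylbuta-1,3-dien-1-yl)oxy]dimethylsilane, via lithium dienolate 10 (not isolated)
Conditions: LDA, THF/DMPU, -78 °C; TBSCl, -78 °C to rt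
Reagents that add atoms: tert-butyldimethylsilyl chloride, CC(C)(C)[Si](C)(C)Cl
Why: Gamma-deprotonation of the senecioate and O-silylation is the standard way to silyl dienolates; the geometry of the ketene acetal is of no consequence.

Step 6
Reactants: 8 (2E,4R,6R)-3,7-dimethyl-1-oxoocta-2,7-diene-4,6-diyl bis(3-methylbutanoate); 11 tert-butyl[(1-tert-butoxy-3-methylbuta-1,3-dien-1-yl)oxy]dimethylsilane
Product: 13 tert-butyl (2E,5S,6E,8R,10R)-5-hydroxy-3,7,11-trimethyl-8,10-bis[(3-methylbutanoyl)oxy]dodeca-2,6,11-trienoate, via trichlorosilyl ether 12 (not isolated)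
Conditions: SiCl4, bisphosphoramide {[(1,1'-binaphthyl-2,2'-diyl)(NMe)2]P(O)N(Me)}2(CH2)5 (5 mol %, antipode for Si-face attack), i-Pr2NEt (cat.), CH2Cl2, -78 °C; aq NaHCO3/KF
Reagents that add atoms: none
Why: Catalytic enantioselective vinylogous Mukaiyama aldol reaction, for which conjugated aldehydes and senecioate dienolates are the favoured partners; attack through the gamma-carbon C2 on the Si face sets 1S under catalyst control, the C9 centre being too remote to interfere. All fifteen skeletal carbons are now in one chain.

Step 7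
Reactants: 13 tert-butyl (2E,5S,6E,8R,10R)-5-hydroxy-3,7,11-trimethyl-8,10-bis[(3-methylbutanoyl)oxy]dodeca-2,6,11-trienoate
Product: 14 tert-butyl (3R,5S,6E,8R,10R)-5-hydroxy-3,7,11-trimethyl-8,10-bis[(3-methylbutanoyl)oxy]dodeca-6,11-dienoate
Conditions: Cu(OAc)2·H2O (5 mol %), DTBM-SEGPHOS (antipode that gives 3R), (EtO)2MeSiH, t-BuOH, toluene, 0 °C to rt; aq NH4F
Reagents that add atoms: none
Why: Ligand-controlled copper hydride conjugate reduction of a beta,beta-disubstituted enoate, far faster than hydrocupration of the isolated alkenes. It removes the alkene that would otherwise end up next to the cyclobutane, and it sets 3R so that the methyl group later avoids the C10 methyl.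

Step 8
Reactants: 14 tert-butyl (3R,5S,6E,8R,10R)-5-hydroxy-3,7,11-trimethyl-8,10-bis[(3-methylbutanoyl)oxy]dodeca-6,11-dienoate
Product: 16 (3R,5S,6E,8R,10R)-5-[(tert-butyldimethylsilyl)oxy]-3,7,11-trimethyl-8,10-bis[(3-methylbutanoyl)oxy]dodeca-6,11-dienoic acid, via bis-silyl derivative 15 (not isolated)
Conditions: TBSOTf (3.5 equiv), 2,6-lutidine, CH2Cl2, 0 °C to rt; then THF/H2O/AcOH, rt
Reagents that add atoms: tert-butyldimethylsilyl triflate, CC(C)(C)[Si](C)(C)OS(=O)(=O)C(F)(F)F
Why: The silyl triflate silylates the C1 hydroxyl and converts the tert-butyl ester into the silyl ester with loss of isobutene. The labile silyl ester alone is hydrolysed on mild aqueous treatment, so the acid is freed without touching the two secondary esters.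

Step 9
Reactants: 16 (3R,5S,6E,8R,10R)-5-[(tert-butyldimethylsilyl)oxy]-3,7,11-trimethyl-8,10-bis[(3-methylbutanoyl)oxy]dodeca-6,11-dienoic acid
Product: 19 (1R,3R)-1-[(1R,2S,4R,5R,7R)-2-[(tert-butyldimethylsilyl)oxy]-4,7-dimethyl-6-oxobicyclo[3.1.1]heptan-7-yl]-4-methylpent-4-ene-1,3-diyl bis(3-methylbutanoate), via acid chloride 17 (not isolated), via ketene 18 (not isolated)
Conditions: 1-chloro-N,N,2-trimethylprop-1-en-1-amine, CH2Cl2, 0 °C; then slow addition to Et3N, toluene, 110 °C, high dilution
Reagents that add atoms: none
Why: Dehydrochlorination of 17 gives ketene 18, whose carbonyl carbon C5 bonds to the less substituted alkene carbon C11 while positive charge builds at fully substituted C10, which the ketene alpha-carbon C4 captures in a concerted, asynchronous [2+2] cycloaddition. The closest known reaction type is the intramolecular ketene-alkene cycloaddition of geranic- and farnesoic-type acid chlorides, which gives bicyclo[3.1.1]heptan-6-ones. The six-membered ring C5-C4-C3-C2-C1-C11 closes through C5-C11 and the cyclobutanone C4-C5-C11-C10 through C4-C10, that is the crossed, 1,3-bridged mode; the fused bicyclo[3.2.0] mode would put the charge on secondary C11 and is disfavoured by the trisubstituted alkene. C10 and C11 are related by suprafacial addition to the E-alkene, which places the C10 methyl over the C1-C3 bridge and C9 on the opposite face, pointing towards C5 as ring C requires, and C4 is fixed by the bridge. The absolute sense comes from the 1S centre: C2 must rise out of the alkene plane towards the ketene, and of the two groups left on C1 the one that lies beside the cis C10 methyl is H on the wanted face and the bulky silyloxy group on the other (allylic 1,3-strain), so the silyloxy group ends on the carbonyl-bridge side. The 3R methyl lies on that same uncrowded side and reinforces the preference. The isopropenyl group is too far from the ketene to compete, and esters and silyl ether are inert to Et3N.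

Step 10
Reactants: 19 bicyclic cyclobutanone (name as in step 9)
Product: 20 N-tosylhydrazone of 19 at C5 (C5=N-NHTs; all stereocentres as in 19)
Conditions: TsNHNH2, EtOH, 50 °C
Reagents that add atoms: 4-methylbenzenesulfonohydrazide, Cc1ccc(cc1)S(=O)(=O)NN
Why: Hydrazone formation at the only ketone; cyclobutanones of this bicyclic type are known to condense with hydrazines (they undergo Wolff-Kishner reduction), and neither alpha-carbon can epimerise because both are bridgeheads.

Step 11
Reactants: 20 N-tosylhydrazone of 19
Product: 22 (1S,3R,4S,5S,7R,9R,10R,11R)-1-[(tert-butyldimethylsilyl)oxy]longipinane-7,9-diyl bis(3-methylbutanoate), via tricyclic tosylhydrazide 21 (not isolated)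
Conditions: Fe(acac)3 (0.3 equiv), PhSiH3, EtOH, 60 °C; then Et3N, reflux
Reagents that add atoms: none
Why: Iron hydride hydrogen atom transfer to the only alkene gives the tertiary C6 radical, which adds to the C5=N carbon (reductive alkylation of alkene-tethered tosylhydrazones, an alkylative Wolff-Kishner reaction); loss of sulfinate and N2 from 21 leaves C5-H. The C9 chain hangs over one face of C5 only, so ring C can close only with 5S, and the new methyl completes the gem-dimethyl group.

Step 12
Reactants: 22 (1S,3R,4S,5S,7R,9R,10R,11R)-1-[(tert-butyldimethylsilyl)oxy]longipinane-7,9-diyl bis(3-methylbutanoate)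
Product: 23 (1S,3R,4S,5S,7R,9R,10R,11R)-1-hydroxylongipinane-7,9-diyl bis(3-methylbutanoate)
Conditions: HF·pyridine, THF, 0 °C to rt
Reagents that add atoms: none
Why: Fluoride-mediated cleavage of a secondary silyl ether under buffered acidic conditions, which should neither hydrolyse nor migrate the esters.

Step 13
Reactants: 23 (1S,3R,4S,5S,7R,9R,10R,11R)-1-hydroxylongipinane-7,9-diyl bis(3-methylbutanoate)
Product: 25 (4R,5S,7R,9R,10R,11R)-1-oxolongip-2-ene-7,9-diyl bis(3-methylbutanoate) (target), via saturated ketone 24 (not isolated)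
Conditions: IBX (4 equiv), DMSO, rt, then 75 °C
Reagents that add atoms: none
Why: IBX oxidises the carbinol to ketone 24 and, on warming, dehydrogenates it to the enone; enolisation is possible only towards C2 because C11 is a bridgehead, so C2=C3 is the only alkene that can form. The two auxiliary centres C1 and C3 are erased, and the six stereocentres of the target remain untouched.

## Compound list

1 | 3-methylbut-3-en-2-one | CC(=O)C(C)=C | starting material
2 | (E)-4,4-dimethoxy-2-methylbut-2-enal | COC(OC)/C=C(C)/C=O | starting material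
3 | 3-methylbuta-1,3-dien-2-yl diisopinocampheylborinate | C=C(C)C(=C)OB([C@@H]1C[C@@H]2C[C@H]([C@H]1C)C2(C)C)[C@@H]1C[C@@H]2C[C@H]([C@H]1C)C2(C)C | intermediate
4 | diisopinocampheylborinate (boron aldolate) of 5 | COC(OC)/C=C(C)/[C@H](OB([C@@H]1C[C@@H]2C[C@H]([C@H]1C)C2(C)C)[C@@H]1C[C@@H]2C[C@H]([C@H]1C)C2(C)C)CC(=O)C(C)=C | intermediate
5 | (5R,6E)-5-hydroxy-8,8-dimethoxy-2,6-dimethylocta-1,6-dien-3-one | COC(OC)/C=C(C)/[C@H](O)CC(=O)C(C)=C | intermediate
6 | (3R,5R,6E)-3-hydroxy-8,8-dimethoxy-2,6-dimethylocta-1,6-dien-5-yl 3-methylbutanoate | COC(OC)/C=C(C)/[C@H](OC(=O)CC(C)C)C[C@@H](O)C(C)=C | intermediate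
7 | (3R,5R,6E)-8,8-dimethoxy-2,6-dimethylocta-1,6-diene-3,5-diyl bis(3-methylbutanoate) | COC(OC)/C=C(C)/[C@H](OC(=O)CC(C)C)C[C@@H](OC(=O)CC(C)C)C(C)=C | intermediate
8 | (2E,4R,6R)-3,7-dimethyl-1-oxoocta-2,7-diene-4,6-diyl bis(3-methylbutanoate) | O=C/C=C(C)/[C@H](OC(=O)CC(C)C)C[C@@H](OC(=O)CC(C)C)C(C)=C | intermediate
9 | tert-butyl 3-methylbut-2-enoate | CC(C)=CC(=O)OC(C)(C)C | starting material
10 | lithium dienolate of 9 | [Li]OC(OC(C)(C)C)=CC(C)=C | intermediate
11 | tert-butyl[(1-tert-butoxy-3-methylbuta-1,3-dien-1-yl)oxy]dimethylsilane | C=C(C)C=C(OC(C)(C)C)O[Si](C)(C)C(C)(C)C | intermediate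
12 | trichlorosilyl ether of 13 | CC(C)(C)OC(=O)/C=C(C)/C[C@H](O[Si](Cl)(Cl)Cl)/C=C(C)/[C@H](OC(=O)CC(C)C)C[C@@H](OC(=O)CC(C)C)C(C)=C | intermediate
13 | tert-butyl (2E,5S,6E,8R,10R)-5-hydroxy-3,7,11-trimethyl-8,10-bis[(3-methylbutanoyl)oxy]dodeca-2,6,11-trienoate | CC(C)(C)OC(=O)/C=C(C)/C[C@H](O)/C=C(C)/[C@H](OC(=O)CC(C)C)C[C@@H](OC(=O)CC(C)C)C(C)=C | intermediate
14 | tert-butyl (3R,5S,6E,8R,10R)-5-hydroxy-3,7,11-trimethyl-8,10-bis[(3-methylbutanoyl)oxy]dodeca-6,11-dienoate | CC(C)(C)OC(=O)C[C@H](C)C[C@H](O)/C=C(C)/[C@H](OC(=O)CC(C)C)C[C@@H](OC(=O)CC(C)C)C(C)=C | intermediate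
15 | tert-butyldimethylsilyl ester of 16 | CC(C)(C)[Si](C)(C)OC(=O)C[C@H](C)C[C@H](O[Si](C)(C)C(C)(C)C)/C=C(C)/[C@H](OC(=O)CC(C)C)C[C@@H](OC(=O)CC(C)C)C(C)=C | intermediate
16 | (3R,5S,6E,8R,10R)-5-[(tert-butyldimethylsilyl)oxy]-3,7,11-trimethyl-8,10-bis[(3-methylbutanoyl)oxy]dodeca-6,11-dienoic acid | OC(=O)C[C@H](C)C[C@H](O[Si](C)(C)C(C)(C)C)/C=C(C)/[C@H](OC(=O)CC(C)C)C[C@@H](OC(=O)CC(C)C)C(C)=C | intermediate
17 | acid chloride of 16 | ClC(=O)C[C@H](C)C[C@H](O[Si](C)(C)C(C)(C)C)/C=C(C)/[C@H](OC(=O)CC(C)C)C[C@@H](OC(=O)CC(C)C)C(C)=C | intermediate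
18 | ketene from 17 (C5=C4 ketene, chain otherwise as in 16) | O=C=C[C@H](C)C[C@H](O[Si](C)(C)C(C)(C)C)/C=C(C)/[C@H](OC(=O)CC(C)C)C[C@@H](OC(=O)CC(C)C)C(C)=C | intermediate
19 | (1R,3R)-1-[(1R,2S,4R,5R,7R)-2-[(tert-butyldimethylsilyl)oxy]-4,7-dimethyl-6-oxobicyclo[3.1.1]heptan-7-yl]-4-methylpent-4-ene-1,3-diyl bis(3-methylbutanoate) | C[C@@H]1C[C@H](O[Si](C)(C)C(C)(C)C)[C@@H]2C(=O)[C@H]1[C@@]2(C)[C@H](OC(=O)CC(C)C)C[C@@H](OC(=O)CC(C)C)C(C)=C | intermediate
20 | N-tosylhydrazone of 19 at C5 | C[C@@H]1C[C@H](O[Si](C)(C)C(C)(C)C)[C@@H]2C(=NNS(=O)(=O)c3ccc(C)cc3)[C@H]1[C@@]2(C)[C@H](OC(=O)CC(C)C)C[C@@H](OC(=O)CC(C)C)C(C)=C | intermediate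
21 | tricyclic N'-tosylhydrazide (22 with NHNHTs in place of H at C5) | C[C@@H]1C[C@H](O[Si](C)(C)C(C)(C)C)[C@@H]2[C@]3(NNS(=O)(=O)c4ccc(C)cc4)[C@H]1[C@@]2(C)[C@H](OC(=O)CC(C)C)C[C@@H](OC(=O)CC(C)C)C3(C)C | intermediate
22 | (1S,3R,4S,5S,7R,9R,10R,11R)-1-[(tert-butyldimethylsilyl)oxy]longipinane-7,9-diyl bis(3-methylbutanoate) | C[C@@H]1C[C@H](O[Si](C)(C)C(C)(C)C)[C@@H]2[C@@H]3[C@H]1[C@@]2(C)[C@H](OC(=O)CC(C)C)C[C@@H](OC(=O)CC(C)C)C3(C)C | intermediate
23 | (1S,3R,4S,5S,7R,9R,10R,11R)-1-hydroxylongipinane-7,9-diyl bis(3-methylbutanoate) | C[C@@H]1C[C@H](O)[C@@H]2[C@@H]3[C@H]1[C@@]2(C)[C@H](OC(=O)CC(C)C)C[C@@H](OC(=O)CC(C)C)C3(C)C | intermediate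
24 | (3R,4S,5S,7R,9R,10R,11R)-1-oxolongipinane-7,9-diyl bis(3-methylbutanoate) | C[C@@H]1CC(=O)[C@@H]2[C@@H]3[C@H]1[C@@]2(C)[C@H](OC(=O)CC(C)C)C[C@@H](OC(=O)CC(C)C)C3(C)C | intermediate
25 | (4R,5S,7R,9R,10R,11R)-1-oxolongip-2-ene-7,9-diyl bis(3-methylbutanoate) | CC1=CC(=O)[C@@H]2[C@@H]3[C@H]1[C@@]2(C)[C@H](OC(=O)CC(C)C)C[C@@H](OC(=O)CC(C)C)C3(C)C | target

## Step count and least certain steps

Total step count: 13. Longest linear sequence: 12 (steps 1-4 and 6-13).

**Step 9 (key step).**
- What may go wrong:
  - The alkene is flanked by two electron-withdrawing allylic C-O bonds, so the cycloaddition may be slow. The ketene could then dimerise.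
  - The C1 silyl ether oxygen could attack the acyl carbon, giving lactonisation with loss of the silyl group.
  - The high temperature may erode the facial selectivity.
- Fallback, from 16 back to 19: a cationic heterocumulene that is far more electrophilic and reacts at lower temperature.
  - Acid 16 is coupled with pyrrolidine to the pyrrolidine amide F1.
  - Tf2O and 2,4,6-collidine in 1,2-dichloroethane convert it into the keteniminium triflate F2.
  - F2 should close in the same crossed sense to the bicyclic iminium triflate F3.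
  - Aqueous hydrolysis of F3 returns to the route at 19.

**Step 11.**
- What may go wrong:
  - Closure of a seven-membered ring is slow. The tertiary radical may therefore be quenched by the excess hydride source before it reaches C5, giving net hydrogenation of the isopropenyl group.
  - The hydrazone may be reduced.
- Fallback, from 19 back to 22: a chain process in which the concentration of the hydrogen donor is kept low.
  - Cobalt-catalysed hydrochlorination of 19 (Co(BF4)2·6H2O with a salicylaldimine ligand, TsCl, PhSiH3, EtOH) gives the tertiary chloride F4.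
  - Condensation with 1-amino-2-phenylaziridine gives the N-aziridinylimine F5.
  - Slow addition of Bu3SnH/AIBN in refluxing benzene generates the same C6 radical.
  - Addition to C5=N is followed by loss of styrene and N2, and the resulting C5 radical takes up hydrogen, rejoining the route at 22.

**Step 13.**
- What may go wrong: dehydrogenation of the hindered bicyclic ketone may stall at 24, or prolonged heating may degrade the esters.
- Fallback, from 23 back to 25:
  - Dess-Martin oxidation with isolation of 24.
  - Soft enolisation (TMSOTf, Et3N) to the silyl enol ether F6.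
  - Saegusa-Ito oxidation with Pd(OAc)2 in MeCN to 25.

**Step 2.**
- What may go wrong:
  - Hydride transfer to an enone carbonyl may be accompanied by conjugate reduction or polymerisation of the isopropenyl ketone.
  - The acyl group may migrate between O9 and O7.
- Fallback, from 5 back to 7:
  - Hydroxyl-directed anti reduction with Me4NBH(OAc)3 in MeCN/AcOH at low temperature gives the anti-diol F7.
  - Double acylation with 3-methylbutanoyl chloride then arrives directly at 7.

**Step 1.**
- What may go wrong: the enantioface selectivity of boron enolates of methyl ketones is only moderate, which would cost material when the diastereomers are separated after step 6.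
- Fallback, from 2 back to 5: an auxiliary-controlled acetate aldol.
  - The titanium enolate (TiCl4, i-Pr2NEt) of (S)-N-acetyl-4-isopropyl-1,3-thiazolidine-2-thione adds to 2 to give the adduct F8.
  - MeONHMe·HCl and imidazole displace the auxiliary to give the N-methoxy-N-methylamide F9.
  - Excess isopropenylmagnesium bromide converts F9 into 5.

## Further compounds

F1 | step 9 | pyrrolidine amide of 16 | O=C(N1CCCC1)C[C@H](C)C[C@H](O[Si](C)(C)C(C)(C)C)/C=C(C)/[C@H](OC(=O)CC(C)C)C[C@@H](OC(=O)CC(C)C)C(C)=C
F2 | step 9 | keteniminium triflate from F1 | C1CC[N+](=C=C[C@H](C)C[C@H](O[Si](C)(C)C(C)(C)C)/C=C(C)/[C@H](OC(=O)CC(C)C)C[C@@H](OC(=O)CC(C)C)C(C)=C)C1.[O-]S(=O)(=O)C(F)(F)F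
F3 | step 9 | bicyclic pyrrolidinium-ylidene (iminium) triflate corresponding to 19 | C[C@@H]1C[C@H](O[Si](C)(C)C(C)(C)C)[C@@H]2C(=[N+]3CCCC3)[C@H]1[C@@]2(C)[C@H](OC(=O)CC(C)C)C[C@@H](OC(=O)CC(C)C)C(C)=C.[O-]S(=O)(=O)C(F)(F)F
F4 | step 11 | tertiary chloride from 19 (C6-Cl, CMe2Cl in place of isopropenyl) | C[C@@H]1C[C@H](O[Si](C)(C)C(C)(C)C)[C@@H]2C(=O)[C@H]1[C@@]2(C)[C@H](OC(=O)CC(C)C)C[C@@H](OC(=O)CC(C)C)C(C)(C)Cl
F5 | step 11 | N-(2-phenylaziridin-1-yl)imine of F4 at C5 (aziridine carbon as a mixture) | C[C@@H]1C[C@H](O[Si](C)(C)C(C)(C)C)[C@@H]2C(=NN3CC3c3ccccc3)[C@H]1[C@@]2(C)[C@H](OC(=O)CC(C)C)C[C@@H](OC(=O)CC(C)C)C(C)(C)Cl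
F6 | step 13 | trimethylsilyl enol ether of 24 (C1=C2) | C[C@@H]1C=C(O[Si](C)(C)C)[C@@H]2[C@@H]3[C@H]1[C@@]2(C)[C@H](OC(=O)CC(C)C)C[C@@H](OC(=O)CC(C)C)C3(C)C
F7 | step 2 | (3R,5R,6E)-8,8-dimethoxy-2,6-dimethylocta-1,6-diene-3,5-diol | COC(OC)/C=C(C)/[C@H](O)C[C@@H](O)C(C)=C
F8 | step 1 | (3R,4E)-3-hydroxy-6,6-dimethoxy-4-methyl-1-[(4S)-4-isopropyl-2-thioxo-1,3-thiazolidin-3-yl]hex-4-en-1-one | COC(OC)/C=C(C)/[C@H](O)CC(=O)N1[C@@H](C(C)C)CSC1=S
F9 | step 1 | (3R,4E)-3-hydroxy-N,6,6-trimethoxy-N,4-dimethylhex-4-enamide | COC(OC)/C=C(C)/[C@H](O)CC(=O)N(C)OC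
A1 | alternative 1 | fused bicyclo[5.4.0]undecenone C5 mesylate (target skeleton without the C5-C11 bond, C5-OMs inverted relative to C5 of 25) | CC1=CC(=O)C[C@@]2(C)[C@@H]1[C@H](OS(C)(=O)=O)C(C)(C)[C@H](OC(=O)CC(C)C)C[C@H]2OC(=O)CC(C)C
A2 | alternative 2 | (2Z,4E,7R,9R,10E)-3,6,6,10-tetramethyl-1-oxocycloundeca-2,4,10-triene-7,9-diyl bis(3-methylbutanoate) | O=C1/C=C(C)\C=C\C(C)(C)[C@H](OC(=O)CC(C)C)C[C@@H](OC(=O)CC(C)C)/C(C)=C/1
A3 | alternative 2 | zerumbone, (2E,6E,10E)-2,6,9,9-tetramethylcycloundeca-2,6,10-trien-1-one | C/C1=C\CC(C)(C)/C=C/C(=O)/C(C)=C/CC1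
A4 | alternative 3 | longipin-2-en-1-one (25 without the two acyloxy groups) | CC1=CC(=O)[C@@H]2[C@@H]3[C@H]1[C@@]2(C)CCCC3(C)C
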